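## The problem

The target is a cis-fused hydrindenone. Numbering used throughout: C4 is the carbonyl carbon, C5 and C6 are the α- and β-carbons of the enone, C7 is the ring B methylene, C3a and C7a are the ring-fusion carbons, and C1–C3 are the three methylenes of ring C. C3a and C7a are adjacent quaternary carbons, each bearing a methyl group, and they are the only stereocentres (3aR,7aR, methyls cis). A five-membered ring can only be closed cis onto the six-membered ring. So if one centre is set from an outside source of chirality and the other is formed by an intramolecular ring closure, the relative configuration follows automatically. The enone is fully substituted: C5 carries a 2-hydroxy-2-methylpropyl arm and C6 a (2E)-4-aryl-2-methylbut-2-enyl chain, so the E geometry of a trisubstituted alkene also has to be secured. Three groups are fragile. The first CH2 of the C6 chain is doubly allylic and vinylogously acidic, so base can move the alkene into conjugation. The tertiary alcohol stands 1,4 to the ketone and can cyclise or dehydrate in acid. The aryl group is an electron-rich hydroquinone monoether that is easily oxidised. The feature that opens the molecule is that C7a is bonded to a ring C methylene (C1). In a cyclohexane precursor C7a is a tertiary C–H carbon lying 1,5 to the end carbon of a three-carbon arm on C3a, which is the geometry for a carbenoid C–H insertion with retention.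

## Retrosynthesis

**34 from 33.** The phenol and the tertiary alcohol are carried as triisopropylsilyl and triethylsilyl ethers. Both fall to buffered fluoride, the only deprotection that is neither basic nor acidic enough to disturb the skipped dienone or the 1,4-hydroxy ketone.

**33 from 24 and 32 (C6–CH2 bond).** The side chain is joined as an sp2–sp3 bond between a C6 vinylstannane (24) and the E allylic bromide 32. The obvious neighbour, conjugate addition of a side-chain cuprate to an enone followed by re-oxidation, needs an unsymmetrical allylic nucleophile. That nucleophile can attack through either terminus and can lose its alkene geometry by metallotropic shift. With the polarity reversed the allyl unit is the electrophile, palladium couples it at the primary carbon, and the geometry made in the fragment is kept. The coupling is neutral, so the base-sensitive product survives.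

**24 from 19 via 23, 22 and 21 (oxygen at C6, then tin).** A nucleophilic C6 is reached from the β-triflyloxy enone 23. The triflate comes from the 1,3-diketone 22, made from enone 19 by conjugate borylation, oxidation to 21 and oxidation of the alcohol. The sequence puts the heteroatom on C6 without ambiguity. The only selectivity asked for is triflation of the C6 oxygen in preference to the C4 oxygen, which sits next to the quaternary C3a.

**19 from 14 and 15 via 16 and 17 (α-arm and unsaturation).** The hydroxyisobutyl arm is a hydrated methallyl group. Ketone 14 enolises only towards C5, so alkylation with 15 is regiospecific. The Markovnikov hydration is placed at 16, before any other alkene exists. Silylation and Saegusa–Ito oxidation of 17 then give 19. Introducing the arm after the side chain would require a dienolate of a base-sensitive skipped dienone, so the order is fixed.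

**14 from 11 via 13 (ring C carbonyl out, ring B carbonyl back).** The cyclopentanone left by the key step is the only ketone in 11. One Wolff–Kishner operation removes it and also cleaves the acetate. Oxidation of 13 then returns the ring B ketone. No selective thioketalisation between two ketones is needed.

**11 from 10 (key disconnection, C1–C7a).** Cutting the bond between C7a and the ring C methylene C1 leaves a 2,3-dimethylcyclohexane with a diazoketone arm on the quaternary carbon. The forward reaction creates the second quaternary centre from a tertiary C–H bond with retention, so only one centre has to be made by asymmetric synthesis. The ring B carbonyl cannot be present as such. A ketone 1,5 to the carbenoid carbon would capture it as a six-membered cyclic carbonyl ylide. A ketal would offer an ether oxygen for oxonium ylide formation, and an ether at the alcohol level would activate its own geminal C–H, which is also 1,5. The carbonyl is therefore carried as the secondary acetate 10, whose geminal C–H is deactivated and whose oxygens are poor donors.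

**10 from 5 via 8 and 7.** The diazoketone comes from acid 8 by acid chloride formation and diazomethane. Acid 8 comes from tert-butyl ester 7, and 7 from keto ester 5 by reduction and acetylation.

**5 from 1, 2 and 3.** A catalytic asymmetric conjugate addition of methyl to 2-methylcyclohexenone (1) sets the methine. Alkylation of the resulting enolate with 3 anti to the new methyl sets the quaternary carbon, giving the cis-dimethyl pair in one flask from commodity materials.

**32 from 25 and 28 via 26, 27, 30 and 31.** The aryl–CH2 bond is cut to an aryllithium and prenyl bromide (28). The E allylic oxygen is added afterwards by selenium dioxide oxidation of the prenyl group, which selects the methyl trans to the chain. The aryl bromide 27 comes from 4-methoxy-2-methylphenol (25) by ortho-bromination and silylation.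

## Roads not taken

**Alternative 1: Diels–Alder construction of ring B on a dimethylcyclopentenedione.**
- **Cut and key step:** the C4–C3a and C7–C7a bonds are cut together. A 1-methoxy-3-silyloxy diene A3 carrying the C5 arm adds to 4,5-dimethylcyclopent-4-ene-1,3-dione A2 under a BINOL/Ti(Oi-Pr)4 Lewis acid (tetravalent titanium) to give cycloadduct A1.
- **Merits:** both quaternary carbons, the cis fusion and ring B arise in one step. Ring B arrives with oxygen already on C6, which the chosen plan buys with four steps (11–14). In convergence and step count to the bicyclic core this road is better.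
- **Weak points:** the dienophile is tetrasubstituted and both reacting carbons carry methyl groups, the least reactive pattern for a cycloaddition. The catalyst would have to control face, regiochemistry and endo selectivity on a dione with two equivalent carbonyl groups. Ring C arrives as a 1,3-dione, so two carbonyl groups must be removed.
- **Comparison:** the chosen plan is longer but forms each quaternary carbon by a reaction type with close precedent (conjugate addition with alkylation, tertiary C–H insertion with retention), and takes its absolute configuration from a simple enone.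

**Alternative 2: electroreductive decarboxylative radical closure of ring B.**
- **Cut and key step:** the C6–C7 bond is cut. Cathodic reduction of N-hydroxyphthalimide ester A5 (zinc sacrificial anode) releases a primary radical that adds 6-endo to the ynone β-carbon and gives enone A4 with the side chain in place.
- **Merits:** it is convergent at a late stage, forms the β-substituted enone and ring B together, and needs neither tin nor the C6 oxygenation sequence. In these respects it is better than the chosen plan.
- **Weak points:** A5 already contains the cis-1,2-dimethylcyclopentane with two different carbonyl arms on vicinal quaternary carbons, so the hardest stereochemical problem is moved, not solved. A4 lacks the C5 arm, and adding it requires a dienolate of the skipped dienone, the most base-sensitive intermediate.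
- **Comparison:** the chosen plan installs the C5 arm early on a simple ketone with one enolisable position and makes the second quaternary carbon stereospecifically.

**Alternative 3: transannular Ireland–Claisen contraction.**
- **Cut and key step:** the C3a–C7a bond is cut. The silyl ketene acetal of the Z-alkenyl nine-membered lactone A7 rearranges [3,3] to cyclopentane acid A6, which carries both quaternary carbons, the future C4 as a carboxylic acid and an E-alkenyl alkyne for building ring B.
- **Merits:** the most congested bond is formed directly and stereospecifically. Its control of the cis relation is as good as that of the C–H insertion.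
- **Weak points:** the precursor is a nine-membered lactone containing a trisubstituted Z alkene and a defined carbinol centre. The rearrangement must join two fully substituted carbons across a medium ring. Ring B still has to be built from A6 with the enone substitution pattern.
- **Comparison:** the chosen plan reaches the same vicinal quaternary pair from a six-membered ring that is never opened, with one catalytic asymmetric step and no medium ring.

Key step: step 5

Assumption: the phosphoramidite enantiomer is the one that delivers methyl to the face giving the (3S) methine of 4. Centres that are created and later destroyed (C5 in 16, 17, 20 and 21; C6 in 20 and 21) are left unassigned.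

## Route

Step 1
Reactants: 1 2-methylcyclohex-2-en-1-one; 2 trimethylaluminium; 3 tert-butyl bromoacetate
Product: 5 tert-butyl 2-[(1R,2S)-1,2-dimethyl-6-oxocyclohexyl]acetate, via aluminium enolate 4 (not isolated)
Conditions: copper thiophene-2-carboxylate CuO2CC4H3S (2 mol %, monovalent copper), BINOL-derived bis(1-phenylethyl)amine phosphoramidite (4 mol %), Et2O, −30 °C; then MeLi (1 equiv), THF/HMPA; then 3, −30 to 0 °C
Reagents that add atoms: none
Why: Copper-catalysed asymmetric conjugate addition followed by enolate alkylation: the ligand-bound methylcopper species adds to one face of 1 to set the (S)-methine of 4, and the lithium aluminate enolate formed with MeLi is alkylated by 3 anti to that methyl, which fixes the quaternary centre as R and places the two methyl groups cis.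

Step 2
Reactants: 5 tert-butyl 2-[(1R,2S)-1,2-dimethyl-6-oxocyclohexyl]acetate
Product: 7 tert-butyl 2-[(1R,2S,6R)-6-acetoxy-1,2-dimethylcyclohexyl]acetate, via hydroxy ester 6 (not isolated)
Conditions: NaBH4, MeOH, 0 °C; extractive work-up; Ac2O, pyridine, DMAP, CH2Cl2, rt
Reagents that add atoms: acetic anhydride, CC(=O)OC(C)=O
Why: Hydride reduction then acylation: axial hydride delivery anti to the axial quaternary methyl should give mainly the equatorial (6R) alcohol, and immediate acetylation prevents lactonisation onto the ester. This centre only masks the ring B carbonyl and is erased in step 7, so a minor epimer converges.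

Step 3
Reactants: 7 tert-butyl 2-[(1R,2S,6R)-6-acetoxy-1,2-dimethylcyclohexyl]acetate
Product: 8 2-[(1R,2S,6R)-6-acetoxy-1,2-dimethylcyclohexyl]acetic acid
Conditions: CF3CO2H, CH2Cl2, 0 °C to rt
Reagents that add atoms: none
Why: Acidolysis of the tert-butyl ester (E1 loss of 2-methylpropene) frees the acid without touching the secondary acetate.

Step 4
Reactants: 8 2-[(1R,2S,6R)-6-acetoxy-1,2-dimethylcyclohexyl]acetic acid
Product: 10 (1R,2R,3S)-2-(3-diazo-2-oxopropyl)-2,3-dimethylcyclohexyl acetate, via acid chloride 9 (not isolated)
Conditions: (COCl)2, DMF (cat.), CH2Cl2, 0 °C; evaporate; CH2N2 (excess), Et2O, 0 °C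
Reagents that add atoms: oxalyl chloride, ClC(=O)C(=O)Cl (chlorine of intermediate 9 only); diazomethane, C=[N+]=[N-]
Why: Acylation of diazomethane by an acid chloride (first stage of the Arndt–Eistert sequence); excess diazomethane consumes the HCl, and the acetate and all stereocentres are untouched.

Step 5
Reactants: 10 (1R,2R,3S)-2-(3-diazo-2-oxopropyl)-2,3-dimethylcyclohexyl acetate
Product: 11 (3aR,4R,7aS)-3a,7a-dimethyl-2-oxooctahydro-1H-inden-4-yl acetate
Conditions: Rh2(OAc)4 (1 mol %, divalent rhodium), CH2Cl2, reflux, slow addition of 10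
Reagents that add atoms: none
Why: Loss of N2 from 10 at rhodium gives an electrophilic rhodium carbenoid, which inserts into the tertiary C3–H bond of the cyclohexane through a concerted, asynchronous three-centre transition state; the closest known reaction type is the Rh2(OAc)4-catalysed 1,5 C–H insertion of α-diazo ketones that gives cyclopentanones beside quaternary carbons. Ring C closes in the 1,5 mode: the carbenoid carbon, the ketone carbon, the arm CH2, the quaternary carbon and the methine carbon become the five-membered ring. The new quaternary centre C7a is formed with retention at the reacting C–H bond, so its configuration is controlled by the (S)-methine set in step 1, and the cis relation of arm and hydrogen gives the cis ring fusion. The step needs site selectivity for this C–H bond over the acetoxy-bearing C–H (also 1,5), over the primary C–H bonds of the neighbouring methyl, and over Wolff rearrangement or carbene dimerisation. The tertiary C–H bond is the most electron-rich, the acetoxy group deactivates its geminal C–H towards the electrophilic carbenoid, and slow addition keeps the diazo concentration low. Holding the ring B carbonyl at the alcohol level as an acetate removes the ketone oxygen that would otherwise trap the carbenoid as a six-membered cyclic carbonyl ylide.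

Step 6
Reactants: 11 (3aR,4R,7aS)-3a,7a-dimethyl-2-oxooctahydro-1H-inden-4-yl acetate
Product: 13 (3aR,4R,7aR)-3a,7a-dimethyloctahydro-1H-inden-4-ol, via hydroxy hydrazone 12 (not isolated)
Conditions: N2H4·H2O, KOH, diethylene glycol, 130 then 200 °C
Reagents that add atoms: hydrazine, NN (nitrogen atoms of intermediate 12 only)
Why: Wolff–Kishner reduction: the unhindered cyclopentanone forms the hydrazone, which loses N2 under KOH at 200 °C to leave the ring C methylene. The same alkaline medium saponifies the acetate, so no separate deprotection is needed.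

Step 7
Reactants: 13 (3aR,4R,7aR)-3a,7a-dimethyloctahydro-1H-inden-4-ol
Product: 14 (3aR,7aR)-3a,7a-dimethyloctahydro-4H-inden-4-one
Conditions: Dess–Martin periodinane, NaHCO3, CH2Cl2, rt
Reagents that add atoms: none
Why: Dess–Martin oxidation of the hindered secondary alcohol returns the ring B ketone under neutral conditions; both ring-fusion carbons are quaternary and cannot epimerise.

Step 8
Reactants: 14 (3aR,7aR)-3a,7a-dimethyloctahydro-4H-inden-4-one; 15 3-bromo-2-methylprop-1-ene
Product: 16 (3aR,7aR)-3a,7a-dimethyl-5-(2-methylprop-2-en-1-yl)octahydro-4H-inden-4-one (C5 epimers)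
Conditions: LiN(i-Pr)2, THF, −78 °C; 15, −78 to 0 °C
Reagents that add atoms: none
Why: Enolate alkylation: 14 can enolise only towards C5 because C3a is quaternary, so a single enolate is alkylated by the allylic bromide. The C5 configuration is irrelevant because C5 becomes sp2 in step 10.

Step 9
Reactants: 16 (3aR,7aR)-3a,7a-dimethyl-5-(2-methylprop-2-en-1-yl)octahydro-4H-inden-4-one
Product: 17 (3aR,7aR)-5-(2-hydroxy-2-methylpropyl)-3a,7a-dimethyloctahydro-4H-inden-4-one (C5 epimers)
Conditions: Co(acac)2 (cat., divalent cobalt), PhSiH3, O2 (1 atm), THF, rt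
Reagents that add atoms: dioxygen, O=O
Why: Mukaiyama hydration (cobalt-catalysed hydrogen-atom transfer, Markovnikov): the 1,1-disubstituted alkene gives the tertiary radical and then the tertiary alcohol, while the ketone is inert. It is done here because no other alkene is yet present.

Step 10
Reactants: 17 (3aR,7aR)-5-(2-hydroxy-2-methylpropyl)-3a,7a-dimethyloctahydro-4H-inden-4-one
Product: 19 (3aR,7aR)-3a,7a-dimethyl-5-[2-methyl-2-(triethylsilyloxy)propyl]-1,2,3,3a,7,7a-hexahydro-4H-inden-4-one, via bis-silyl enol ether 18 (not isolated)
Conditions: Et3SiOTf (2.5 equiv), Et3N, CH2Cl2, 0 °C; concentrate; Pd(OAc)2 (10 mol %, divalent palladium), O2, DMSO, 60 °C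
Reagents that add atoms: triethylsilyl trifluoromethanesulfonate, CC[Si](CC)(CC)OS(=O)(=O)C(F)(F)F
Why: Silyl enol ether formation and Saegusa–Ito oxidation: the silyl triflate caps the tertiary alcohol and the only possible enol, and the palladium enolate then loses the ring β-hydrogen at C6 to give the conjugated endocyclic enone.

Step 11
Reactants: 19 (3aR,7aR)-3a,7a-dimethyl-5-[2-methyl-2-(triethylsilyloxy)propyl]-1,2,3,3a,7,7a-hexahydro-4H-inden-4-one
Product: 21 (3aR,7aR)-6-hydroxy-3a,7a-dimethyl-5-[2-methyl-2-(triethylsilyloxy)propyl]octahydro-4H-inden-4-one (C5 and C6 unassigned), via pinacol boronate 20 (not isolated)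
Conditions: B2pin2, CuCl (5 mol %, monovalent copper), NaOt-Bu, bis(2-diphenylphosphinophenyl) ether, MeOH, THF, rt; then NaBO3·4H2O, THF/H2O, rt
Reagents that add atoms: bis(pinacolato)diboron, CC1(C)OB(OC1(C)C)B1OC(C)(C)C(C)(C)O1 (boron of intermediate 20 only); sodium perborate, [Na+].[O-]OB=O
Why: Copper-catalysed conjugate borylation followed by oxidation of the C–B bond: the boryl–copper species adds to the unsubstituted β-carbon C6, and perborate converts the boronate into the alcohol, which places oxygen on C6 regiospecifically.

Step 12
Reactants: 21 (3aR,7aR)-6-hydroxy-3a,7a-dimethyl-5-[2-methyl-2-(triethylsilyloxy)propyl]octahydro-4H-inden-4-one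
Product: 22 (3aR,7aR)-6-hydroxy-3a,7a-dimethyl-5-[2-methyl-2-(triethylsilyloxy)propyl]-1,2,3,3a,7,7a-hexahydro-4H-inden-4-one (enol form of the 4,6-dione)
Conditions: Dess–Martin periodinane, CH2Cl2, rt
Reagents that add atoms: none
Why: Dess–Martin oxidation of a β-hydroxy ketone to the β-diketone, which should rest as the enol; the stereocentres at C5 and C6 disappear.

Step 13
Reactants: 22 (3aR,7aR)-6-hydroxy-3a,7a-dimethyl-5-[2-methyl-2-(triethylsilyloxy)propyl]-1,2,3,3a,7,7a-hexahydro-4H-inden-4-one
Product: 23 (3aR,7aR)-3a,7a-dimethyl-5-[2-methyl-2-(triethylsilyloxy)propyl]-4-oxo-2,3,3a,4,7,7a-hexahydro-1H-inden-6-yl trifluoromethanesulfonate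
Conditions: Tf2O, Et3N, CH2Cl2, −78 °C
Reagents that add atoms: trifluoromethanesulfonic anhydride, O=S(=O)(OS(=O)(=O)C(F)(F)F)C(F)(F)F
Why: O-Sulfonylation of a 1,3-diketone enolate: the oxygen on C6 is flanked by a CH2 whereas that on C4 sits beside the quaternary C3a, so triflation should occur at the C6 oxygen and leave the C4 carbonyl.

Step 14
Reactants: 23 (3aR,7aR)-3a,7a-dimethyl-5-[2-methyl-2-(triethylsilyloxy)propyl]-4-oxo-2,3,3a,4,7,7a-hexahydro-1H-inden-6-yl trifluoromethanesulfonate
Product: 24 (3aR,7aR)-3a,7a-dimethyl-5-[2-methyl-2-(triethylsilyloxy)propyl]-6-(trimethylstannyl)-1,2,3,3a,7,7a-hexahydro-4H-inden-4-one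
Conditions: Me3SnSnMe3, Pd(PPh3)4 (5 mol %, zerovalent palladium), LiCl, THF, 65 °C
Reagents that add atoms: hexamethylditin, C[Sn](C)(C)[Sn](C)(C)C
Why: Palladium-catalysed stannylation of a vinyl triflate (oxidative addition, transmetalation from the distannane, reductive elimination) turns C6 from an electrophilic into a nucleophilic sp2 carbon.

Step 15
Reactants: 25 4-methoxy-2-methylphenol
Product: 26 2-bromo-4-methoxy-6-methylphenol
Conditions: N-bromosuccinimide, CH2Cl2, 0 °C
Reagents that add atoms: N-bromosuccinimide, O=C1CCC(=O)N1Br
Why: Electrophilic aromatic bromination: the position para to the hydroxyl is blocked, so bromine enters the free ortho position, which the hydroxyl activates more strongly than the methoxy group activates its own ortho positions.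

Step 16
Reactants: 26 2-bromo-4-methoxy-6-methylphenol
Product: 27 (2-bromo-4-methoxy-6-methylphenoxy)tri(propan-2-yl)silane
Conditions: i-Pr3SiOTf, 2,6-lutidine, CH2Cl2, 0 °C to rt
Reagents that add atoms: triisopropylsilyl trifluoromethanesulfonate, CC(C)[Si](C(C)C)(C(C)C)OS(=O)(=O)C(F)(F)F
Why: Silylation of the phenol: the bulky silyl group resists butyllithium and 1,3-migration to the ortho carbanion in step 17 and is removed by fluoride at the end.

Step 17
Reactants: 27 (2-bromo-4-methoxy-6-methylphenoxy)tri(propan-2-yl)silane; 28 1-bromo-3-methylbut-2-ene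
Product: 30 [4-methoxy-2-methyl-6-(3-methylbut-2-en-1-yl)phenoxy]tri(propan-2-yl)silane, via aryllithium 29 (not isolated)
Conditions: n-BuLi, THF, −78 °C; 28, −78 °C to rt
Reagents that add atoms: n-butyllithium, [Li]CCCC (lithium of intermediate 29 only)
Why: Halogen–lithium exchange followed by SN2 alkylation of the aryllithium at the primary carbon of the allylic bromide installs the prenyl group.

Step 18
Reactants: 30 [4-methoxy-2-methyl-6-(3-methylbut-2-en-1-yl)phenoxy]tri(propan-2-yl)silane
Product: 31 (2E)-4-[5-methoxy-3-methyl-2-(triisopropylsilyloxy)phenyl]-2-methylbut-2-en-1-ol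
Conditions: SeO2 (0.3 equiv), t-BuOOH, CH2Cl2, rt
Reagents that add atoms: tert-butyl hydroperoxide, CC(C)(C)OO
Why: Selenium dioxide allylic oxidation (ene reaction then [2,3]-sigmatropic shift) attacks the methyl group trans to the chain on the more substituted alkene carbon, the established way to make (E)-allylic alcohols from prenyl groups.

Step 19
Reactants: 31 (2E)-4-[5-methoxy-3-methyl-2-(triisopropylsilyloxy)phenyl]-2-methylbut-2-en-1-ol
Product: 32 {2-[(2E)-4-bromo-3-methylbut-2-en-1-yl]-4-methoxy-6-methylphenoxy}tri(propan-2-yl)silane
Conditions: CBr4, PPh3, CH2Cl2, 0 °C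
Reagents that add atoms: carbon tetrabromide, BrC(Br)(Br)Br
Why: Appel bromination converts the primary allylic alcohol into the bromide by SN2 displacement without allylic transposition, so the E geometry is kept.

Step 20
Reactants: 24 (3aR,7aR)-3a,7a-dimethyl-5-[2-methyl-2-(triethylsilyloxy)propyl]-6-(trimethylstannyl)-1,2,3,3a,7,7a-hexahydro-4H-inden-4-one; 32 {2-[(2E)-4-bromo-3-methylbut-2-en-1-yl]-4-methoxy-6-methylphenoxy}tri(propan-2-yl)silane
Product: 33 (3aR,7aR)-6-{(2E)-4-[5-methoxy-3-methyl-2-(triisopropylsilyloxy)phenyl]-2-methylbut-2-en-1-yl}-3a,7a-dimethyl-5-[2-methyl-2-(triethylsilyloxy)propyl]-1,2,3,3a,7,7a-hexahydro-4H-inden-4-one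
Conditions: Pd2(dba)3 (5 mol %, zerovalent palladium), AsPh3, CuI (cat.), N-methylpyrrolidone, 40 °C
Reagents that add atoms: none
Why: Stille coupling of an alkenylstannane with an allylic bromide: oxidative addition gives the π-allyl palladium species, the vinyl group is transferred from tin, and reductive elimination occurs at the unsubstituted CH2 terminus with the E alkene intact. The neutral conditions spare the doubly allylic CH2 of the product.

Step 21
Reactants: 33 (3aR,7aR)-6-{(2E)-4-[5-methoxy-3-methyl-2-(triisopropylsilyloxy)phenyl]-2-methylbut-2-en-1-yl}-3a,7a-dimethyl-5-[2-methyl-2-(triethylsilyloxy)propyl]-1,2,3,3a,7,7a-hexahydro-4H-inden-4-one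
Product: 34 (3aR,7aR)-5-(2-hydroxy-2-methylpropyl)-6-[(2E)-4-(2-hydroxy-5-methoxy-3-methylphenyl)-2-methylbut-2-en-1-yl]-3a,7a-dimethyl-1,2,3,3a,7,7a-hexahydro-4H-inden-4-one (CNP0158008.2)
Conditions: Bu4NF, AcOH, THF, 0 °C to rt
Reagents that add atoms: none
Why: Fluoride-mediated desilylation buffered with acetic acid removes the aryl triisopropylsilyl and the tertiary triethylsilyl ethers without base- or acid-induced isomerisation of the skipped dienone.

## Compound list

1 | 2-methylcyclohex-2-en-1-one | CC1=CCCCC1=O | starting material
2 | trimethylaluminium | C[Al](C)C | starting material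
3 | tert-butyl bromoacetate | CC(C)(C)OC(=O)CBr | starting material
4 | {[(3S)-2,3-dimethylcyclohex-1-en-1-yl]oxy}dimethylalumane (aluminium enolate) | C[Al](C)OC1=C(C)[C@@H](C)CCC1 | intermediate
5 | tert-butyl 2-[(1R,2S)-1,2-dimethyl-6-oxocyclohexyl]acetate | O=C1[C@](C)(CC(=O)OC(C)(C)C)[C@@H](C)CCC1 | intermediate
6 | tert-butyl 2-[(1R,2S,6R)-6-hydroxy-1,2-dimethylcyclohexyl]acetate | O[C@H]1[C@](C)(CC(=O)OC(C)(C)C)[C@@H](C)CCC1 | intermediate
7 | tert-butyl 2-[(1R,2S,6R)-6-acetoxy-1,2-dimethylcyclohexyl]acetate | CC(=O)O[C@H]1[C@](C)(CC(=O)OC(C)(C)C)[C@@H](C)CCC1 | intermediate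
8 | 2-[(1R,2S,6R)-6-acetoxy-1,2-dimethylcyclohexyl]acetic acid | CC(=O)O[C@H]1[C@](C)(CC(=O)O)[C@@H](C)CCC1 | intermediate
9 | 2-[(1R,2S,6R)-6-acetoxy-1,2-dimethylcyclohexyl]acetyl chloride | CC(=O)O[C@H]1[C@](C)(CC(=O)Cl)[C@@H](C)CCC1 | intermediate
10 | (1R,2R,3S)-2-(3-diazo-2-oxopropyl)-2,3-dimethylcyclohexyl acetate | CC(=O)O[C@H]1[C@](C)(CC(=O)C=[N+]=[N-])[C@@H](C)CCC1 | intermediate
11 | (3aR,4R,7aS)-3a,7a-dimethyl-2-oxooctahydro-1H-inden-4-yl acetate | CC(=O)O[C@H]1[C@]2(C)CC(=O)C[C@]2(C)CCC1 | intermediate
12 | (3aR,4R,7aS)-2-hydrazinylidene-3a,7a-dimethyloctahydro-1H-inden-4-ol | O[C@H]1[C@]2(C)CC(=NN)C[C@]2(C)CCC1 | intermediate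
13 | (3aR,4R,7aR)-3a,7a-dimethyloctahydro-1H-inden-4-ol | O[C@H]1[C@]2(C)CCC[C@]2(C)CCC1 | intermediate
14 | (3aR,7aR)-3a,7a-dimethyloctahydro-4H-inden-4-one | O=C1[C@]2(C)CCC[C@]2(C)CCC1 | intermediate
15 | 3-bromo-2-methylprop-1-ene | C=C(C)CBr | starting material
16 | (3aR,7aR)-3a,7a-dimethyl-5-(2-methylprop-2-en-1-yl)octahydro-4H-inden-4-one (C5 unassigned) | O=C1[C@]2(C)CCC[C@]2(C)CCC1CC(C)=C | intermediate
17 | (3aR,7aR)-5-(2-hydroxy-2-methylpropyl)-3a,7a-dimethyloctahydro-4H-inden-4-one (C5 unassigned) | O=C1[C@]2(C)CCC[C@]2(C)CCC1CC(C)(C)O | intermediate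
18 | (3aR,7aR)-3a,7a-dimethyl-4-(triethylsilyloxy)-5-[2-methyl-2-(triethylsilyloxy)propyl]-2,3,3a,6,7,7a-hexahydro-1H-indene | CC[Si](CC)(CC)OC1[C@]2(C)CCC[C@]2(C)CCC=1CC(C)(C)O[Si](CC)(CC)CC | intermediate
19 | (3aR,7aR)-3a,7a-dimethyl-5-[2-methyl-2-(triethylsilyloxy)propyl]-1,2,3,3a,7,7a-hexahydro-4H-inden-4-one | O=C1[C@]2(C)CCC[C@]2(C)CC=C1CC(C)(C)O[Si](CC)(CC)CC | intermediate
20 | (3aR,7aR)-3a,7a-dimethyl-5-[2-methyl-2-(triethylsilyloxy)propyl]-6-(4,4,5,5-tetramethyl-1,3,2-dioxaborolan-2-yl)octahydro-4H-inden-4-one (C5, C6 unassigned) | O=C1[C@]2(C)CCC[C@]2(C)CC(B3OC(C)(C)C(C)(C)O3)C1CC(C)(C)O[Si](CC)(CC)CC | intermediate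
21 | (3aR,7aR)-6-hydroxy-3a,7a-dimethyl-5-[2-methyl-2-(triethylsilyloxy)propyl]octahydro-4H-inden-4-one (C5, C6 unassigned) | O=C1[C@]2(C)CCC[C@]2(C)CC(O)C1CC(C)(C)O[Si](CC)(CC)CC | intermediate
22 | (3aR,7aR)-6-hydroxy-3a,7a-dimethyl-5-[2-methyl-2-(triethylsilyloxy)propyl]-1,2,3,3a,7,7a-hexahydro-4H-inden-4-one (enol of the 4,6-dione) | O=C1[C@]2(C)CCC[C@]2(C)CC(O)=C1CC(C)(C)O[Si](CC)(CC)CC | intermediate
23 | (3aR,7aR)-3a,7a-dimethyl-5-[2-methyl-2-(triethylsilyloxy)propyl]-4-oxo-2,3,3a,4,7,7a-hexahydro-1H-inden-6-yl trifluoromethanesulfonate | O=C1[C@]2(C)CCC[C@]2(C)CC(OS(=O)(=O)C(F)(F)F)=C1CC(C)(C)O[Si](CC)(CC)CC | intermediate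
24 | (3aR,7aR)-3a,7a-dimethyl-5-[2-methyl-2-(triethylsilyloxy)propyl]-6-(trimethylstannyl)-1,2,3,3a,7,7a-hexahydro-4H-inden-4-one | O=C1[C@]2(C)CCC[C@]2(C)CC([Sn](C)(C)C)=C1CC(C)(C)O[Si](CC)(CC)CC | intermediate
25 | 4-methoxy-2-methylphenol | COc1ccc(O)c(C)c1 | starting material
26 | 2-bromo-4-methoxy-6-methylphenol | COc1cc(C)c(O)c(Br)c1 | intermediate
27 | (2-bromo-4-methoxy-6-methylphenoxy)tri(propan-2-yl)silane | COc1cc(C)c(O[Si](C(C)C)(C(C)C)C(C)C)c(Br)c1 | intermediate
28 | 1-bromo-3-methylbut-2-ene | CC(C)=CCBr | starting material
29 | [5-methoxy-3-methyl-2-(triisopropylsilyloxy)phenyl]lithium | COc1cc(C)c(O[Si](C(C)C)(C(C)C)C(C)C)c([Li])c1 | intermediate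
30 | [4-methoxy-2-methyl-6-(3-methylbut-2-en-1-yl)phenoxy]tri(propan-2-yl)silane | COc1cc(C)c(O[Si](C(C)C)(C(C)C)C(C)C)c(CC=C(C)C)c1 | intermediate
31 | (2E)-4-[5-methoxy-3-methyl-2-(triisopropylsilyloxy)phenyl]-2-methylbut-2-en-1-ol | COc1cc(C)c(O[Si](C(C)C)(C(C)C)C(C)C)c(C/C=C(\C)CO)c1 | intermediate
32 | {2-[(2E)-4-bromo-3-methylbut-2-en-1-yl]-4-methoxy-6-methylphenoxy}tri(propan-2-yl)silane | COc1cc(C)c(O[Si](C(C)C)(C(C)C)C(C)C)c(C/C=C(\C)CBr)c1 | intermediate
33 | (3aR,7aR)-6-{(2E)-4-[5-methoxy-3-methyl-2-(triisopropylsilyloxy)phenyl]-2-methylbut-2-en-1-yl}-3a,7a-dimethyl-5-[2-methyl-2-(triethylsilyloxy)propyl]-1,2,3,3a,7,7a-hexahydro-4H-inden-4-one | COc1cc(C)c(O[Si](C(C)C)(C(C)C)C(C)C)c(C/C=C(\C)CC2=C(CC(C)(C)O[Si](CC)(CC)CC)C(=O)[C@]3(C)CCC[C@]3(C)C2)c1 | intermediate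
34 | (3aR,7aR)-5-(2-hydroxy-2-methylpropyl)-6-[(2E)-4-(2-hydroxy-5-methoxy-3-methylphenyl)-2-methylbut-2-en-1-yl]-3a,7a-dimethyl-1,2,3,3a,7,7a-hexahydro-4H-inden-4-one | COc1cc(C)c(O)c(C/C=C(\C)CC2=C(CC(C)(C)O)C(=O)[C@]3(C)CCC[C@]3(C)C2)c1 | target

## Step count and least certain steps

Total: 21 steps. Longest linear sequence: 16 steps (steps 1–14, 20, 21); the side-chain fragment takes 5 steps (15–19).

**Step 5 (key step).** The most likely failure is loss of site selectivity. The acetoxy-bearing C–H is also 1,5 to the carbenoid and could be inserted, or the acceptor-only carbenoid could undergo Wolff rearrangement or dimerise, because a mono-stabilised carbenoid is very reactive and not very discriminating. Fallback: the same bond is formed from a more selective acceptor/acceptor carbenoid. It sets out from acid 8 and returns at 11. Acid 8 is homologated (carbonyldiimidazole, then the magnesium salt of monomethyl malonate) to methyl 4-[(1R,2S,6R)-6-acetoxy-1,2-dimethylcyclohexyl]-3-oxobutanoate F1. Regitz diazo transfer (4-acetamidobenzenesulfonyl azide, Et3N) gives the α-diazo-β-keto ester F2. Rh2(OAc)4 closes ring C to the bicyclic β-keto ester F3, and Krapcho dealkoxycarbonylation (LiCl, wet DMSO, heat) gives 11.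

**Step 20.** The most likely failure is slow transmetalation from the tetrasubstituted, electron-poor vinylstannane. The π-allyl palladium intermediate would then have time to homocouple or to scramble its geometry, and the stannane could be protodestannylated. Fallback: the roles of the partners are reversed. It sets out from 32 and 23 and returns at 33. Bromide 32 is converted (B2pin2, palladium catalysis) into the (E)-allyl pinacol boronate F4, and a Suzuki–Miyaura coupling with vinyl triflate 23 under a bulky ligand that favours the linear product gives 33. The hindered partner then only has to undergo oxidative addition.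

**Step 13.** The most likely failure is sulfonylation at the C4 oxygen, giving the regioisomeric triflate, because the two enol forms of 22 interconvert and the steric bias may be incomplete. Fallback: the leaving group is placed on C6 by conjugate addition, so no choice between two oxygens arises. It sets out from 19 and returns at 24. Thiophenol adds to 19 (Et3N) to give the β-phenylthio ketone F5. Chlorination with N-chlorosuccinimide and loss of HCl gives the β-phenylthio enone F6. Addition–elimination of a trimethylstannyl cuprate then gives 24.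

**Step 1.** The most likely failure is incomplete alkylation of the hindered tetrasubstituted aluminate enolate, leaving protonated 2,3-dimethylcyclohexanone, because a quaternary carbon is formed next to a tertiary one by a weakly nucleophilic enolate. Fallback: the two bonds are made in separate operations. It sets out from 1 and 2 and returns at 5. The aluminium enolate from the conjugate addition is trapped with Me3SiOTf and isolated as trimethyl{[(3S)-2,3-dimethylcyclohex-1-en-1-yl]oxy}silane F7. MeLi then releases the regiodefined lithium enolate, which is alkylated with 3 in THF/HMPA to give 5.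

## Further compounds

F1 | step 5 | methyl 4-[(1R,2S,6R)-6-acetoxy-1,2-dimethylcyclohexyl]-3-oxobutanoate | CC(=O)O[C@H]1[C@](C)(CC(=O)CC(=O)OC)[C@@H](C)CCC1
F2 | step 5 | methyl 4-[(1R,2S,6R)-6-acetoxy-1,2-dimethylcyclohexyl]-2-diazo-3-oxobutanoate | CC(=O)O[C@H]1[C@](C)(CC(=O)C(=[N+]=[N-])C(=O)OC)[C@@H](C)CCC1
F3 | step 5 | methyl (3aR,4R,7aS)-4-acetoxy-3a,7a-dimethyl-2-oxooctahydro-1H-indene-1-carboxylate (C1 unassigned) | CC(=O)O[C@H]1[C@]2(C)CC(=O)C(C(=O)OC)[C@]2(C)CCC1
F4 | step 20 | {4-methoxy-2-methyl-6-[(2E)-3-methyl-4-(4,4,5,5-tetramethyl-1,3,2-dioxaborolan-2-yl)but-2-en-1-yl]phenoxy}tri(propan-2-yl)silane | COc1cc(C)c(O[Si](C(C)C)(C(C)C)C(C)C)c(C/C=C(\C)CB2OC(C)(C)C(C)(C)O2)c1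
F5 | step 13 | (3aR,7aR)-3a,7a-dimethyl-5-[2-methyl-2-(triethylsilyloxy)propyl]-6-(phenylsulfanyl)octahydro-4H-inden-4-one (C5, C6 unassigned) | O=C1[C@]2(C)CCC[C@]2(C)CC(Sc3ccccc3)C1CC(C)(C)O[Si](CC)(CC)CC
F6 | step 13 | (3aR,7aR)-3a,7a-dimethyl-5-[2-methyl-2-(triethylsilyloxy)propyl]-6-(phenylsulfanyl)-1,2,3,3a,7,7a-hexahydro-4H-inden-4-one | O=C1[C@]2(C)CCC[C@]2(C)CC(Sc3ccccc3)=C1CC(C)(C)O[Si](CC)(CC)CC
F7 | step 1 | trimethyl{[(3S)-2,3-dimethylcyclohex-1-en-1-yl]oxy}silane | C[Si](C)(C)OC1=C(C)[C@@H](C)CCC1
A1 | alternative 1 | endo cycloadduct, cis-dimethyl hydrindene trione equivalent | CO[C@@H]1[C@]2(C)C(=O)CC(=O)[C@]2(C)CC(O[Si](C)(C)C)=C1CC(C)(C)O[Si](CC)(CC)CC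
A2 | alternative 1 | 4,5-dimethylcyclopent-4-ene-1,3-dione | CC1=C(C)C(=O)CC1=O
A3 | alternative 1 | (1E)-1-methoxy-2-[2-methyl-2-(triethylsilyloxy)propyl]-3-(trimethylsilyloxy)buta-1,3-diene | CO/C=C(\CC(C)(C)O[Si](CC)(CC)CC)C(=C)O[Si](C)(C)C
A4 | alternative 2 | silyl-protected bicyclic enone lacking the C5 arm | COc1cc(C)c(O[Si](C)(C)C(C)(C)C)c(C/C=C(\C)CC2=CC(=O)[C@]3(C)CCC[C@]3(C)C2)c1
A5 | alternative 2 | N-hydroxyphthalimide ester of the cis-1,2-dimethylcyclopentane ynone acid | COc1cc(C)c(O[Si](C)(C)C(C)(C)C)c(C/C=C(\C)CC#CC(=O)[C@]2(C)CCC[C@]2(C)CC(=O)ON2C(=O)c3ccccc3C2=O)c1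
A6 | alternative 3 | cis-1,2-dimethyl-2-[(E)-5-(trimethylsilyl)pent-1-en-4-ynyl]cyclopentane-1-carboxylic acid | OC(=O)[C@]1(C)CCC[C@]1(C)/C=C/CC#C[Si](C)(C)C
A7 | alternative 3 | (Z)-nine-membered lactone with (R)-carbinol centre, 3,7-dimethyl-9-[3-(trimethylsilyl)prop-2-ynyl]oxonan-7-en-2-one (α-methyl centre immaterial) | O=C1O[C@H](CC#C[Si](C)(C)C)/C=C(C)\CCCC1C
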